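Readings and results are calculated for substances that don't exist, noise included.

Take the ratio of D found to L converted, the D share: Friday's last reading gives 0.497. Converted L stands as D or as X, so equal D and X mean a share of 0.5. That is the zero of your scale, and a share above it says D stands ahead of X.

| setting | Monday's | Friday's | teal | blue | grey |
|---|---|---|---|---|---|
| L | 0.34 M | 0.75 M | 0.50 M | 0.50 M | 0.50 M |
| G | 54 mM (held) | 54 mM (held) | 54 mM (held) | 54 mM (held) | 54 mM (held) |
| temperature | −15 °C | −4 °C | 0 °C |  | −20 °C |
| remark | run made earlier | run made earlier |  | at −20 °C until 5.0 min, from then on at 0 °C |  |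
| time |  |  | 10 min | 10 min | 10 min |

- Monday's (time / min: D / %, L / %): 0.667: 1.8, 97.4; 2.00: 6.0, 93.0; 3.00: 7.8, 90.0; 5.00: 11.3, 83.8; 8.00: 15.5, 75.8; 10.0: 16.5, 70.7; 12.0: 18.5, 65.8
- Friday's (time / min: D / %, L / %): 0.833: 6.5, 92.1; 1.50: 10.6, 85.2; 2.50: 14.0, 76.5; 3.00: 15.6, 72.7; 4.00: 18.4, 66.4; 5.00: 20.9, 59.3; 6.00: 23.1, 53.5

(scatter of a reading: 0.3 percentage points)

- at the start none of Z is dissolved
- candidate steps: L + Z <-> D + J; D <-> X; G <-> Z

* which flask leads in amount of D, in percent of the L charged ("all alike" within 1.5 percentage points) (teal / blue / grey / all alike)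
* how much D is there at the end, in percent of the L charged: teal
* how much D is there at the end, in percent of the L charged: blue
* how much D is there at the end, in percent of the L charged: grey

Now read the runs as a ladder. First rung, Z: in Friday's run ln[L] gives 0.0988 /min from the first reading and 0.104 /min from the last, so these readings show no lag in the supply of Z beyond their scatter, and over them L goes pseudo-first-order. Monday's run gives 0.0349 /min.

Second rung, X: Friday's share falls from 0.823 to the zero of the scale within 6.00 min, which is shorter than the 9.62 min of the third rung, the loss of L. So in my estimate for the warm flasks, D is the share times the conversion.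

My own reckoning carries ln k straight along the temperature:

k at 0 °C = 0.155 /min
k at −20 °C = 0.0212 /min

I use the rate of L as a clock for X. Blue's warm minutes then count for 7.45 min on Friday's clock, past its last reading, so teal and blue take Friday's share. Grey's time counts for 6.08 min on Monday's clock, so I give grey the share of Monday's nearest reading, at 5.00 min, 0.698.

teal: 78.8% converted, D = 39.2%
blue: 58.6% converted, D = 29.1%
grey: 19.1% converted, D = 13.3%

The forecast says teal leads, with 35% in teal, 27.3% in blue and 12.7% in grey. Its teal stands below mine, and it reads the share lower than I do: “The equilibrium D share is about 0.4”.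

The flasks give 37.1% in teal, 29.6% in blue and 12.6% in grey, so teal leads.

    L + Z ⇌ D + J (K = 9.60, k = 0.380 /M/min, Ea = 60.0 kJ/mol, ΔH = 32.0 kJ/mol)
    D ⇌ X (K = 2.00, k = 0.0890 /min, Ea = 72.0 kJ/mol, ΔH = −18.0 kJ/mol)
    G ⇌ Z, rate k3*(csat - [Z]) (kL = 35.0 /min)
    (constants at −20 °C)

Teal's D on its 75.4% conversion is a share of 0.492 and blue's is 0.511, both close to the zero of the scale, while grey's stands at 0.693. Teal's D stands at that level because of the loss of D to X, both ways: with that step taken away, teal holds 71.5% instead of 37.1%. Carry Friday's share to blue read at 40 min, with 88.0% converted: it gives 43.7%, and that flask holds 42.6%.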